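Eta and delta were best kept in one unit, the mole of partner spent per mole of substrate charged.

- eta: substrate 0.20 M; partner 0.300 M; initiator 4.0 mM; time 20 h
- delta: substrate 0.20 M; partner 0.750 M; initiator 4.0 mM; time 20 h

    initiator → 2 initiating radical (k1 = 2.9 × 10⁻⁵ s⁻¹)
    substrate + initiating radical → chain carrier (k2 = 5700 M⁻¹ s⁻¹)
    partner + chain carrier → target + initiating radical (k3 = 3400 M⁻¹ s⁻¹)
    2 chain carrier → ended chains (k4 = 5.9 × 10⁸ M⁻¹ s⁻¹)
    partner + target → over-reaction product (k5 = 2.4 × 10⁻⁴ M⁻¹ s⁻¹)
    substrate ⇌ dormant form (K6 = 2.0, k6 = 1.3 × 10⁻⁵ s⁻¹)
    partner → decomposed reagent (k7 = 2.0 × 10⁻⁵ s⁻¹)

- which of these there is most of at the end, counted by the substrate in it, eta (over-reaction product / substrate / target / chain carrier)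
- which of these there is most of at the end, counted by the substrate in it, delta (over-reaction product / substrate / target / chain carrier)
- the largest of these amounts at the end, in percent of the substrate charged, eta
- the largest of these amounts at the end, in percent of the substrate charged, delta

- a species is counted by the substrate in it: one ended chains counts as two
- a doubled species enters its step squared and goes two at a time
- run time (eta): 20 h

Eta and delta look nearly the same, since they differ in the partner charge. Each target made costs one partner, each over-reaction product costs a second on the same substrate, and each decomposed reagent costs one. So I wrote the balance: charged partner = [partner] + [decomposed reagent] + [target] + 2[over-reaction product]. Eta holds 1.50 partner per substrate and delta 3.75. I called this ratio of charges the partner budget.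

Taking a substrate through to over-reaction product costs two partners, and eta's budget is smaller than that, while delta's is larger. If the whole substrate charge in eta reached target and the whole partner charge went to the chain and to over-reaction, target stood at 50.0%. That was rough. Partner decays with a half-life of 9.6 h, shorter than the run, which raises the eta figure. I committed to target for eta, at about that figure. For delta, target has a half-life of 1.07 h with partner as charged, far shorter than the run, so I expected over-reaction product to lead, though the budget gave me no figure.

The forecast said target at 48% for eta, slightly below my figure, and over-reaction product at 93% for delta. Its ground for eta was that “the partner is used up by the chain, its own decay and over-reaction before all the substrate converts”.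

The simulation gave target at 49.1% for eta, with over-reaction product at 30.2%, and over-reaction product at 91.8% for delta, with target at 4.81%. The forecast held on each point.

At 20.0 h, eta had 0.61% of its partner left. Target plus twice over-reaction product came to 1.10 of the substrate charge and decomposed reagent to 0.395, which together make up the budget of 1.50. Ten times the time left eta's target at 48.9%, so eta had come to rest as far as target goes. Delta still held 9.1% of its partner, and by 200 h its target had slipped to 3.86% while over-reaction product rose from 91.8% to 94.5%.

The neighbour with 0.12 M of partner has a budget of 0.600, below one, so target plus twice over-reaction product cannot pass that share of the substrate charge. The computed flask ended with target at 27.6%, over-reaction product at 6.99% and 29% of its substrate unreacted, with partner, the limiting reagent, down to 1.2% of its charge: 0.416 of the budget went to those two products and 0.176 to decomposed reagent.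

Its constants are assumed; the run is a simulation.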